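**Strategy.** The route rests on disconnecting the C7–C11 bond of the cis-fused α-methylene-γ-lactone (ring O–C6–C7–C11–C12). This maps the contiguous C6(O)/C7(C)/C8(O) triad onto a C6 phosphonoacetate flanking a trans C7–C8 epoxide. In one operation the tethered phosphonate carbanion C11 opens the epoxide at C7 with inversion, which closes the lactone, fixes C7 and unveils the C8 hydroxyl that later carries the isovalerate. The precursor is a threo epoxy ester bearing the C2–C5 silyl enyne, a silyl-protected C15 oxygen, and the C10 oxygen tied to C1 as an acetonide, so no silyl group can migrate to the liberated C8 oxygen.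

Key step: step 11

**Remarks on the chemistry.**
- Atoms keep the numbering of the target: C1 ketone, C2/C3 furanone alkene, C4 bearing C15, C5 alkene CH, C6 lactone OCH, C7, C8 isovalerate CH, C9 CH2, C10 quaternary with methyl C14, C11–C13 methylene lactone.
- C6 and C3 are cis across C4=C5 in every intermediate. CIP calls this one geometry Z in the iodoalkenes 13 and 14, E in the enynes 16–27, and Z in the furanones 28 and 29.
- Descriptors at C6 and C7 also change with the substituents. Real inversions occur only at C6 (step 10) and C7 (step 11).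
- C11 of 19 and C1 of 26 form as epimer mixtures; both carbons become sp2 later.
- Protecting groups in precursor 18 were chosen for three reasons. The C1/C10 acetonide cannot migrate and is removed in one operation. The C15 TBDPS ether survives that acid step and is removed last. The TMS cap on C2 is converted directly into the iodoalkyne.
- In step 8 the unreacted (4R)-epimer of 13 is separated and can be recycled by inversion.

**Route**

Step 1
Reactants: 1 methallyl alcohol
Product: 2 [(2S)-2-methyloxiran-2-yl]methanol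
Conditions: Ti(OiPr)4 (cat.), L-(+)-diethyl tartrate (cat.), t-BuOOH, 4 Å MS, CH2Cl2, −20 °C
Reagents that add atoms: tert-butyl hydroperoxide, CC(C)(C)OO
Why: Katsuki–Sharpless asymmetric epoxidation, in which the L-(+)-tartrate titanium complex delivers the peroxide oxygen to one face of the allylic alcohol and so sets the quaternary centre that becomes C10.

Step 2
Reactants: 2 [(2S)-2-methyloxiran-2-yl]methanol; 3 vinylmagnesium bromide
Product: 4 (2R)-2-methylpent-4-ene-1,2-diol
Conditions: 3 (2.5 equiv.), CuI (cat.), THF, −30 to 0 °C; aq. NH4Cl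
Reagents that add atoms: none
Why: Copper-catalysed Grignard opening of the epoxide (SN2) should occur at the unhindered CH2 terminus (C9) after the first equivalent has deprotonated the hydroxyl, attaching the C7=C8 vinyl unit without touching the C10 stereocentre.

Step 3
Reactants: 4 (2R)-2-methylpent-4-ene-1,2-diol
Product: 5 (4R)-2,2,4-trimethyl-4-(prop-2-en-1-yl)-1,3-dioxolane
Conditions: 2,2-dimethoxypropane, PPTS (cat.), CH2Cl2, rt
Reagents that add atoms: 2,2-dimethoxypropane, COC(C)(C)OC
Why: Acid-catalysed transacetalisation closes the five-membered isopropylidene acetal across the C1 and C10 oxygens.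

Step 4
Reactants: 5 allyl dioxolane; 6 (2E)-but-2-enal
Product: 7 (2E)-4-[(4R)-2,2,4-trimethyl-1,3-dioxolan-4-yl]but-2-enal
Conditions: 6 (excess), second-generation Hoveyda–Grubbs catalyst (cat.), CH2Cl2, 40 °C
Reagents that add atoms: none
Why: Olefin cross-metathesis of a terminal alkene with an enal partner should give the thermodynamically favoured E-enal with loss of propene, adding C6 as the aldehyde.

Step 5
Reactants: 8 prop-2-yn-1-ol
Product: 9 tert-butyl(diphenyl)(prop-2-yn-1-yloxy)silane
Conditions: TBDPSCl, imidazole, CH2Cl2, 0 °C to rt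
Reagents that add atoms: tert-butyl(chloro)diphenylsilane, CC(C)(C)[Si](Cl)(c1ccccc1)c1ccccc1
Why: Imidazole-promoted silylation of a primary alcohol gives the TBDPS ether, chosen because it survives the aqueous acid of step 15.

Step 6
Reactants: 9 tert-butyl(diphenyl)(prop-2-yn-1-yloxy)silane; 7 enal
Product: 11 (5E)-1-{[tert-butyl(diphenyl)silyl]oxy}-7-[(4R)-2,2,4-trimethyl-1,3-dioxolan-4-yl]hept-5-en-2-yn-4-ol as both C4 epimers, via lithium acetylide 10 (not isolated)
Conditions: n-BuLi, THF, −78 °C; then 7, −78 °C; aq. NH4Cl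
Reagents that add atoms: none
Why: 1,2-Addition of a lithium acetylide to the enal carbonyl at low temperature forms the C5–C6 bond, and no control at C6 is sought because step 8 selects one epimer.

Step 7
Reactants: 11 enynol (both C6 epimers)
Product: 13 (2Z,5E)-1-{[tert-butyl(diphenyl)silyl]oxy}-2-iodo-7-[(4R)-2,2,4-trimethyl-1,3-dioxolan-4-yl]hepta-2,5-dien-4-ol as both C4 epimers, via cyclic alkenylaluminate 12 (not isolated)
Conditions: NaAlH2(OCH2CH2OMe)2, THF, 0 °C; then I2, −78 to 0 °C; aq. Rochelle salt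
Reagents that add atoms: iodine, [I][I]
Why: Hydroxyl-directed trans-hydroalumination of the propargylic alcohol places hydride on C5 and aluminium on C4 in a five-membered aluminate, and iodinolysis with retention should give the iodoalkene with C6 cis to iodine, the geometry the ring alkene needs.

Step 8
Reactants: 13 iodo dienol (both C6 epimers)
Product: 14 (1R,2Z)-4-{[tert-butyl(diphenyl)silyl]oxy}-3-iodo-1-[(2R,3R)-3-{[(4R)-2,2,4-trimethyl-1,3-dioxolan-4-yl]methyl}oxiran-2-yl]but-2-en-1-ol
Conditions: Ti(OiPr)4, D-(−)-diisopropyl tartrate, t-BuOOH (0.6 equiv.), 4 Å MS, CH2Cl2, −20 °C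
Reagents that add atoms: tert-butyl hydroperoxide, CC(C)(C)OO
Why: Sharpless kinetic resolution, in which with D-(−)-tartrate only the (4S)-epimer of 13 reaches the matched transition state, so oxygen adds to one face of the E C7=C8 alkene to give the erythro epoxy alcohol with the C8–O configuration of the target, while the other epimer and the electron-poor, A(1,3)-strained iodoalkene stay untouched.

Step 9
Reactants: 14 erythro epoxy alcohol (iodoalkene); 15 ethynyl(trimethyl)silane
Product: 16 (1R,2E)-3-({[tert-butyl(diphenyl)silyl]oxy}methyl)-1-[(2R,3R)-3-{[(4R)-2,2,4-trimethyl-1,3-dioxolan-4-yl]methyl}oxiran-2-yl]-5-(trimethylsilyl)pent-2-en-4-yn-1-ol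
Conditions: PdCl2(PPh3)2 (cat.), CuI (cat.), Et3N, THF, rt
Reagents that add atoms: none
Why: Sonogashira coupling of the alkenyl iodide with the terminal alkyne proceeds with retention of alkene geometry under mild amine conditions that leave the epoxy alcohol intact, installing C2 and C3.

Step 10
Reactants: 16 erythro epoxy enynol; 17 (diethoxyphosphoryl)acetic acid
Product: 18 (1S,2E)-3-({[tert-butyl(diphenyl)silyl]oxy}methyl)-1-[(2S,3R)-3-{[(4R)-2,2,4-trimethyl-1,3-dioxolan-4-yl]methyl}oxiran-2-yl]-5-(trimethylsilyl)pent-2-en-4-yn-1-yl (diethoxyphosphoryl)acetate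
Conditions: PPh3, DIAD, THF, 0 °C to rt
Reagents that add atoms: none
Why: Mitsunobu esterification, in which the carboxylate of the acidic phosphonoacetic acid displaces the alkoxyphosphonium group by SN2 and so inverts C6, turning the erythro alcohol into the threo ester needed for a cis lactone.

Step 11
Reactants: 18 threo epoxy phosphonoacetate
Product: 19 diethyl [(4R,5S)-5-[(1E)-2-({[tert-butyl(diphenyl)silyl]oxy}methyl)-4-(trimethylsilyl)but-1-en-3-yn-1-yl]-4-{(1R)-1-hydroxy-2-[(4R)-2,2,4-trimethyl-1,3-dioxolan-4-yl]ethyl}-2-oxooxolan-3-yl]phosphonate (both C11 epimers)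
Conditions: LiCl, DBU, MeCN, 0 to 40 °C; then cold aq. citric acid
Reagents that add atoms: none
Why: DBU with LiCl reversibly deprotonates the phosphonoacetate CH2 (C11) to a lithium-chelated stabilised enolate whose carbon attacks C7 anti to the epoxide C7–O bond in an intramolecular SN2 alkylation, the closest known type being lactone-forming epoxide opening by tethered malonate-type ester enolates. The γ-lactone ring O–C6–C7–C11–C12 closes in the 5-exo-tet mode, the breaking C7–O bond lying outside the new ring. C7 is the only stereocentre changed: backside attack inverts it while C6 and C8 are not touched, so the threo ester of the trans epoxide should give the cis-fused lactone with the (8R) carbinol, and C11 forms as an inconsequential epimer mixture. Attack at C7 and not C8 is secured by the three-atom O–C12–C11 tether, which reaches C7 collinearly with the leaving oxygen but could reach C8 only by a 6-endo path across the epoxide. The released C8 alkoxide is protonated at once by protonated DBU and the product rests as its phosphonate enolate, which deactivates C12 and phosphorus toward the C8 hydroxyl and so holds back acyl migration, while the acetonide offers no group that could migrate. Cold buffered acid then returns neutral 19.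

Step 12
Reactants: 19 α-phosphono lactone
Product: 20 (4R,5S)-5-[(1E)-2-({[tert-butyl(diphenyl)silyl]oxy}methyl)-4-(trimethylsilyl)but-1-en-3-yn-1-yl]-4-{(1R)-1-hydroxy-2-[(4R)-2,2,4-trimethyl-1,3-dioxolan-4-yl]ethyl}-3-methylideneoxolan-2-one
Conditions: 37% aq. CH2O, K2CO3, THF, 0 °C
Reagents that add atoms: formaldehyde, C=O
Why: Horner–Wadsworth–Emmons olefination of the α-phosphono lactone with formaldehyde forms the exocyclic C11=C13 alkene and erases the C11 stereocentre under a weak base and short contact that should leave the lactone and the C8 hydroxyl in place.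

Step 13
Reactants: 20 hydroxy methylene lactone; 21 3-methylbutanoic anhydride
Product: 22 C8 3-methylbutanoate of 20
Conditions: DMAP (cat.), Et3N, CH2Cl2, 0 °C to rt
Reagents that add atoms: none
Why: DMAP-catalysed acylation of the only free hydroxyl installs the C8 isovalerate with retention, since the C8–O bond is not broken.

Step 14
Reactants: 22 C8 isovalerate (silyl alkyne)
Product: 23 iodoalkyne (C2–I in place of C2–SiMe3)
Conditions: NIS, AgNO3 (cat.), acetone, rt, dark
Reagents that add atoms: N-iodosuccinimide, O=C1CCC(=O)N1I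
Why: Silver-catalysed iododesilylation converts the alkynylsilane through a silver acetylide into the 1-iodoalkyne at C2 without attacking the alkenes.

Step 15
Reactants: 23 iodoalkyne acetonide
Product: 24 C1/C10 diol (primary C1 hydroxyl, tertiary 10R hydroxyl)
Conditions: AcOH/THF/H2O (3:1:1), 40 °C
Reagents that add atoms: none
Why: Acid-catalysed acetal hydrolysis frees the C1 and C10 hydroxyls in one step under conditions that the primary TBDPS ether, both esters and the iodoalkyne should tolerate.

Step 16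
Reactants: 24 diol
Product: 25 C1 aldehyde with free C10 hydroxyl
Conditions: IBX, DMSO, rt
Reagents that add atoms: none
Why: IBX oxidises the primary C1 alcohol to the aldehyde without cleaving the 1,2-diol, the tertiary C10 hydroxyl being inert and the α-carbon quaternary so that nothing can epimerise.

Step 17
Reactants: 25 iodoalkyne aldehyde
Product: 26 ten-membered enynediol (C1–C2 bond closed, both C1 epimers)
Conditions: CrCl2 (excess), NiCl2 (cat.), degassed THF, rt, slow addition (high dilution)
Reagents that add atoms: none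
Why: Nozaki–Hiyama–Kishi reaction, in which divalent chromium with a trace of NiCl2 turns the iodoalkyne into an alkynylchromium species that adds to the non-enolisable C1 aldehyde under neutral conditions tolerated by the lactone and the ester, closing the ten-membered ring.

Step 18
Reactants: 26 macrocyclic enynediol
Product: 27 macrocyclic α'-hydroxy ynone (C1 ketone)
Conditions: Dess–Martin periodinane, CH2Cl2, 0 °C
Reagents that add atoms: none
Why: Dess–Martin oxidation of the secondary propargylic alcohol gives the ynone and removes the C1 stereocentre, the tertiary C10 hydroxyl being inert.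

Step 19
Reactants: 27 hydroxy ynone
Product: 28 15-O-TBDPS ether of the target (furanone closed)
Conditions: (4-CF3C6H4)3PAuCl (cat.), AgOTf (cat.), toluene, rt
Reagents that add atoms: none
Why: Gold-catalysed cycloisomerisation of an α'-hydroxy ynone, in which monovalent gold activates the C2≡C3 alkyne for transannular 5-endo-dig attack of the C10 hydroxyl at C3 and protodeauration gives the 3(2H)-furanone.

Step 20
Reactants: 28 silyl ether
Product: 29 target, (4Z,6S,7R,8R,10R)-15-hydroxy-1-oxo-3,10-epoxygermacra-2,4,11(13)-trien-12,6-olid-8-yl 3-methylbutanoate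
Conditions: HF·pyridine, pyridine, THF, 0 °C to rt
Reagents that add atoms: none
Why: Fluoride-driven cleavage of the silyl ether under buffered acidic conditions should spare the methylene lactone, the furanone and the isovalerate and release the C15 hydroxyl.

**Compound list**

1 | 2-methylprop-2-en-1-ol (methallyl alcohol) | C=C(C)CO | starting material
2 | [(2S)-2-methyloxiran-2-yl]methanol | C[C@]1(CO)CO1 | intermediate
3 | vinylmagnesium bromide | C=C[Mg]Br | starting material
4 | (2R)-2-methylpent-4-ene-1,2-diol | C[C@](O)(CO)CC=C | intermediate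
5 | (4R)-2,2,4-trimethyl-4-(prop-2-en-1-yl)-1,3-dioxolane | C=CC[C@@]1(C)OC(C)(C)OC1 | intermediate
6 | (2E)-but-2-enal (crotonaldehyde) | C/C=C/C=O | starting material
7 | (2E)-4-[(4R)-2,2,4-trimethyl-1,3-dioxolan-4-yl]but-2-enal | O=C/C=C/C[C@@]1(C)OC(C)(C)OC1 | intermediate
8 | prop-2-yn-1-ol (propargyl alcohol) | C#CCO | starting material
9 | tert-butyl(diphenyl)(prop-2-yn-1-yloxy)silane | C#CCO[Si](c1ccccc1)(c1ccccc1)C(C)(C)C | intermediate
10 | lithium acetylide of 9 | [Li]C#CCO[Si](c1ccccc1)(c1ccccc1)C(C)(C)C | intermediate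
11 | (5E)-1-{[tert-butyl(diphenyl)silyl]oxy}-7-[(4R)-2,2,4-trimethyl-1,3-dioxolan-4-yl]hept-5-en-2-yn-4-ol, both C4 (= C6) epimers | OC(/C=C/C[C@@]1(C)OC(C)(C)OC1)C#CCO[Si](c2ccccc2)(c3ccccc3)C(C)(C)C | intermediate
12 | sodium cyclic alkenylaluminate (Al bound to the C6 oxygen and to C4, two 2-methoxyethoxy ligands) | [Na+].COCCO[Al-]1(OCCOC)OC(/C=C/C[C@@]2(C)OC(C)(C)OC2)C=C1CO[Si](c3ccccc3)(c4ccccc4)C(C)(C)C | intermediate
13 | (2Z,5E)-1-{[tert-butyl(diphenyl)silyl]oxy}-2-iodo-7-[(4R)-2,2,4-trimethyl-1,3-dioxolan-4-yl]hepta-2,5-dien-4-ol, both C4 (= C6) epimers | OC(/C=C/C[C@@]1(C)OC(C)(C)OC1)/C=C(\I)CO[Si](c2ccccc2)(c3ccccc3)C(C)(C)C | intermediate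
14 | (1R,2Z)-4-{[tert-butyl(diphenyl)silyl]oxy}-3-iodo-1-[(2R,3R)-3-{[(4R)-2,2,4-trimethyl-1,3-dioxolan-4-yl]methyl}oxiran-2-yl]but-2-en-1-ol (erythro) | O[C@H](/C=C(\I)CO[Si](c2ccccc2)(c3ccccc3)C(C)(C)C)[C@H]1O[C@@H]1C[C@@]4(C)OC(C)(C)OC4 | intermediate
15 | ethynyl(trimethyl)silane | C#C[Si](C)(C)C | starting material
16 | (1R,2E)-3-({[tert-butyl(diphenyl)silyl]oxy}methyl)-1-[(2R,3R)-3-{[(4R)-2,2,4-trimethyl-1,3-dioxolan-4-yl]methyl}oxiran-2-yl]-5-(trimethylsilyl)pent-2-en-4-yn-1-ol (erythro) | O[C@H](/C=C(/CO[Si](c2ccccc2)(c3ccccc3)C(C)(C)C)C#C[Si](C)(C)C)[C@H]1O[C@@H]1C[C@@]4(C)OC(C)(C)OC4 | intermediate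
17 | (diethoxyphosphoryl)acetic acid | CCOP(=O)(OCC)CC(=O)O | starting material
18 | (1S,2E)-3-({[tert-butyl(diphenyl)silyl]oxy}methyl)-1-[(2S,3R)-3-{[(4R)-2,2,4-trimethyl-1,3-dioxolan-4-yl]methyl}oxiran-2-yl]-5-(trimethylsilyl)pent-2-en-4-yn-1-yl (diethoxyphosphoryl)acetate (threo; key-step precursor) | CCOP(=O)(OCC)CC(=O)O[C@@H](/C=C(/CO[Si](c2ccccc2)(c3ccccc3)C(C)(C)C)C#C[Si](C)(C)C)[C@H]1O[C@@H]1C[C@@]4(C)OC(C)(C)OC4 | intermediate
19 | diethyl [(4R,5S)-5-[(1E)-2-({[tert-butyl(diphenyl)silyl]oxy}methyl)-4-(trimethylsilyl)but-1-en-3-yn-1-yl]-4-{(1R)-1-hydroxy-2-[(4R)-2,2,4-trimethyl-1,3-dioxolan-4-yl]ethyl}-2-oxooxolan-3-yl]phosphonate, both C3 (= C11) epimers (key-step product) | CCOP(=O)(OCC)C1C(=O)O[C@@H](/C=C(/CO[Si](c2ccccc2)(c3ccccc3)C(C)(C)C)C#C[Si](C)(C)C)[C@H]1[C@H](O)C[C@@]4(C)OC(C)(C)OC4 | intermediate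
20 | (4R,5S)-5-[(1E)-2-({[tert-butyl(diphenyl)silyl]oxy}methyl)-4-(trimethylsilyl)but-1-en-3-yn-1-yl]-4-{(1R)-1-hydroxy-2-[(4R)-2,2,4-trimethyl-1,3-dioxolan-4-yl]ethyl}-3-methylideneoxolan-2-one | C=C1C(=O)O[C@@H](/C=C(/CO[Si](c2ccccc2)(c3ccccc3)C(C)(C)C)C#C[Si](C)(C)C)[C@H]1[C@H](O)C[C@@]4(C)OC(C)(C)OC4 | intermediate
21 | 3-methylbutanoic anhydride (isovaleric anhydride) | CC(C)CC(=O)OC(=O)CC(C)C | starting material
22 | (1R)-1-{(2S,3R)-2-[(1E)-2-({[tert-butyl(diphenyl)silyl]oxy}methyl)-4-(trimethylsilyl)but-1-en-3-yn-1-yl]-4-methylidene-5-oxooxolan-3-yl}-2-[(4R)-2,2,4-trimethyl-1,3-dioxolan-4-yl]ethyl 3-methylbutanoate | C=C1C(=O)O[C@@H](/C=C(/CO[Si](c2ccccc2)(c3ccccc3)C(C)(C)C)C#C[Si](C)(C)C)[C@H]1[C@H](OC(=O)CC(C)C)C[C@@]4(C)OC(C)(C)OC4 | intermediate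
23 | iodoalkyne: 22 with iodine in place of the trimethylsilyl group on C2 | C=C1C(=O)O[C@@H](/C=C(/CO[Si](c2ccccc2)(c3ccccc3)C(C)(C)C)C#CI)[C@H]1[C@H](OC(=O)CC(C)C)C[C@@]4(C)OC(C)(C)OC4 | intermediate
24 | diol: 23 with the acetonide removed (C1 CH2OH, 10R tertiary OH, 8R isovalerate, 6S,7R lactone) | C=C1C(=O)O[C@@H](/C=C(/CO[Si](c2ccccc2)(c3ccccc3)C(C)(C)C)C#CI)[C@H]1[C@H](OC(=O)CC(C)C)C[C@@](C)(O)CO | intermediate
25 | aldehyde: 24 with C1 oxidised to CHO (10R tertiary OH free) | C=C1C(=O)O[C@@H](/C=C(/CO[Si](c2ccccc2)(c3ccccc3)C(C)(C)C)C#CI)[C@H]1[C@H](OC(=O)CC(C)C)C[C@@](C)(O)C=O | intermediate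
26 | ten-membered carbocycle C1–C10: C1 secondary propargylic alcohol (both epimers), C2≡C3, (4E)-C4=C5 with C15H2OTBDPS on C4, (6S,7R) cis-fused α-methylene-γ-lactone, (8R) 3-methylbutanoate, (10R) tertiary alcohol with methyl C14 | C=C1C(=O)O[C@H]2/C=C(/CO[Si](c3ccccc3)(c4ccccc4)C(C)(C)C)C#CC(O)[C@@](C)(C[C@@H](OC(=O)CC(C)C)[C@@H]12)O | intermediate
27 | macrocyclic ynone: 26 with C1 as ketone (6S,7R,8R,10R) | C=C1C(=O)O[C@H]2/C=C(/CO[Si](c3ccccc3)(c4ccccc4)C(C)(C)C)C#CC(=O)[C@@](C)(C[C@@H](OC(=O)CC(C)C)[C@@H]12)O | intermediate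
28 | 15-O-[tert-butyl(diphenyl)silyl] ether of the target (4Z,6S,7R,8R,10R; furanone O bridging C3 and C10) | C=C1C(=O)O[C@H]2/C=C(/CO[Si](c5ccccc5)(c6ccccc6)C(C)(C)C)C3=CC(=O)[C@@](C)(C[C@@H](OC(=O)CC(C)C)[C@@H]12)O3 | intermediate
29 | (4Z,6S,7R,8R,10R)-15-hydroxy-1-oxo-3,10-epoxygermacra-2,4,11(13)-trien-12,6-olid-8-yl 3-methylbutanoate (CNP0171896.2) | C=C1C(=O)O[C@H]2/C=C(/CO)C3=CC(=O)[C@@](C)(C[C@@H](OC(=O)CC(C)C)[C@@H]12)O3 | target

**Step count.** Total: 20 steps. Longest linear sequence: 19 steps (steps 1–4 and 6–20); step 5 is a one-step side branch.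

**Steps most likely to fail**

1. Step 11 (epoxide-opening lactonisation). The highly stabilised carbanion may alkylate sluggishly, 6-endo opening at C8 may compete, or the lactone acyl group may transfer to the liberated C8 oxygen. Fallback: make the same C7–C11 bond with a malonate carbanion and introduce the methylene by decarboxylative Mannich methylenation instead of olefination. It sets out from 16. Mitsunobu esterification with monoallyl malonate (PPh3, DIAD) would give the inverted allyl malonate diester F1. NaH in THF would close it to the α-(allyloxycarbonyl) lactone F2. Pd(PPh3)4 with morpholine would remove the allyl group to give the α-carboxy lactone F3. Aqueous formaldehyde with diethylamine in buffered acetic acid would then give, with loss of CO2, the methylene lactone 20, where the route is rejoined.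

2. Step 17 (chromium-mediated ring closure). Strain in the forming cyclodecenyne may slow cyclisation so that oligomerisation or simple reduction of the carbon–iodine bond takes over. Fallback: form the C1–C2 bond by an aldol reaction and the furanone by cyclodehydration, so that no cyclic alkyne is ever made. It sets out from 22. AgNO3-catalysed protodesilylation in aqueous acetone would give the terminal alkyne F4. Hydration catalysed by Ph3PAuNTf2 in wet dioxane would give the methyl enone F5 (C3 ketone, C2 methyl). Aqueous acetic acid would give the diol F6, and IBX the non-enolisable aldehyde F7. Soft enolisation of the methyl ketone (c-Hex2BCl, Et3N) and intramolecular aldol addition to C1 would give the ten-membered β-hydroxy ketone F8. Dess–Martin oxidation would give the 1,3-diketone F9. TsOH in toluene would then close the C10 hydroxyl onto C3 with loss of water to give the furanone 28, where the route is rejoined.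

3. Step 10 (Mitsunobu inversion with the phosphonoacetic acid). The hindered C6 alcohol, flanked by the epoxide and the trisubstituted alkene, may be activated but displaced incompletely, with elimination or ester formation with retention. Fallback: separate inversion from acylation. It sets out from 14. Mitsunobu reaction with 4-nitrobenzoic acid would give the inverted 4-nitrobenzoate F10. K2CO3 in methanol at 0 °C would give the threo epoxy alcohol F11; this is done at the iodoalkene stage so that no alkynylsilane is exposed to methoxide. Sonogashira coupling with 15 would give the threo enynol F12. DCC/DMAP esterification with 17, which does not touch the C6–O bond, would then give the precursor 18, where the route is rejoined.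

Further compounds
F1 | step 11 | allyl malonate diester of the C6-inverted (threo) epoxy enynol | C=CCOC(=O)CC(=O)O[C@@H](/C=C(/CO[Si](c2ccccc2)(c3ccccc3)C(C)(C)C)C#C[Si](C)(C)C)[C@H]1O[C@@H]1C[C@@]4(C)OC(C)(C)OC4
F2 | step 11 | α-(allyloxycarbonyl) cis-lactone with free C8 hydroxyl (C11 epimers) | C=CCOC(=O)C1C(=O)O[C@@H](/C=C(/CO[Si](c2ccccc2)(c3ccccc3)C(C)(C)C)C#C[Si](C)(C)C)[C@H]1[C@H](O)C[C@@]4(C)OC(C)(C)OC4
F3 | step 11 | α-carboxy cis-lactone with free C8 hydroxyl (C11 epimers) | OC(=O)C1C(=O)O[C@@H](/C=C(/CO[Si](c2ccccc2)(c3ccccc3)C(C)(C)C)C#C[Si](C)(C)C)[C@H]1[C@H](O)C[C@@]4(C)OC(C)(C)OC4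
F4 | step 17 | terminal alkyne: 22 with hydrogen in place of the trimethylsilyl group | C=C1C(=O)O[C@@H](/C=C(/CO[Si](c2ccccc2)(c3ccccc3)C(C)(C)C)C#C)[C@H]1[C@H](OC(=O)CC(C)C)C[C@@]4(C)OC(C)(C)OC4
F5 | step 17 | methyl enone: C3 acetyl group on C4 (acetonide intact) | C=C1C(=O)O[C@@H](/C=C(/CO[Si](c2ccccc2)(c3ccccc3)C(C)(C)C)C(C)=O)[C@H]1[C@H](OC(=O)CC(C)C)C[C@@]4(C)OC(C)(C)OC4
F6 | step 17 | methyl enone C1/C10 diol | C=C1C(=O)O[C@@H](/C=C(/CO[Si](c2ccccc2)(c3ccccc3)C(C)(C)C)C(C)=O)[C@H]1[C@H](OC(=O)CC(C)C)C[C@@](C)(O)CO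
F7 | step 17 | methyl enone C1 aldehyde with free C10 hydroxyl | C=C1C(=O)O[C@@H](/C=C(/CO[Si](c2ccccc2)(c3ccccc3)C(C)(C)C)C(C)=O)[C@H]1[C@H](OC(=O)CC(C)C)C[C@@](C)(O)C=O
F8 | step 17 | ten-membered β-hydroxy ketone (C1 carbinol, C2 methylene, C3 ketone) | C=C1C(=O)O[C@H]2/C=C(/CO[Si](c3ccccc3)(c4ccccc4)C(C)(C)C)C(=O)CC(O)[C@@](C)(C[C@@H](OC(=O)CC(C)C)[C@@H]12)O
F9 | step 17 | ten-membered 1,3-diketone (C1 and C3 ketones, free C10 hydroxyl) | C=C1C(=O)O[C@H]2/C=C(/CO[Si](c3ccccc3)(c4ccccc4)C(C)(C)C)C(=O)CC(=O)[C@@](C)(C[C@@H](OC(=O)CC(C)C)[C@@H]12)O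
F10 | step 10 | C6-inverted 4-nitrobenzoate of the iodoalkene epoxy alcohol | O=C(O[C@@H](/C=C(\I)CO[Si](c2ccccc2)(c3ccccc3)C(C)(C)C)[C@H]1O[C@@H]1C[C@@]4(C)OC(C)(C)OC4)c5ccc(cc5)[N+](=O)[O-]
F11 | step 10 | threo epoxy alcohol (iodoalkene) | O[C@@H](/C=C(\I)CO[Si](c2ccccc2)(c3ccccc3)C(C)(C)C)[C@H]1O[C@@H]1C[C@@]4(C)OC(C)(C)OC4
F12 | step 10 | threo epoxy enynol | O[C@@H](/C=C(/CO[Si](c2ccccc2)(c3ccccc3)C(C)(C)C)C#C[Si](C)(C)C)[C@H]1O[C@@H]1C[C@@]4(C)OC(C)(C)OC4
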